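**Retrosynthetic overview**
1. Target 14 comes from hexamethyl ether 13 by cleavage of the six aryl methyl ethers.
2. The C3–O bond of 13 is disconnected to two molecules of one monomer 11. The forward step is an enantioselective oxidative dehydrodimerisation, and it sets the only stereocentre.
3. Monomer 11 comes from tetralone 9 by exhaustive aerobic oxidation. Tetralone 9 comes from indanone 6 by the key step, a one-carbon ring expansion through a 1,2-aryl shift.
4. Indanone 6 comes from 1,2,4-trimethoxybenzene 3 and 2-ethylacrylic acid 4, which fixes the oxygen/ethyl regiochemistry. Compound 3 comes from 1,4-benzoquinone 1.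
5. Ring order: benzenoid ring (from 1), then the five-membered ring, which is enlarged to six and oxidised to the quinone. The two bicycles are joined last.

**Stereochemistry:** the iodane of step 6 is used as the enantiomer that delivers (S)-13. The sense of induction has to be checked on the first run (ECD or X-ray of 13). The two iodane enantiomers are equally accessible.

**Reagent for step 6 (not numbered):** Ar*I(OAc)2 is {2,6-bis[1-(mesitylcarbamoyl)ethoxy]phenyl}-λ3-iodanediyl diacetate. It is made beforehand from the commercial C2-symmetric iodoarene with peracetic acid in AcOH.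
SMILES: CC(Oc1cccc(OC(C)C(=O)Nc2c(C)cc(C)cc2C)c1I(OC(C)=O)OC(C)=O)C(=O)Nc1c(C)cc(C)cc1C

Step 1
Reactants: 1 1,4-benzoquinone
Product: 2 benzene-1,2,4-triyl triacetate
Conditions: Ac2O, cat. H2SO4, 40–50 °C
Reagents that add atoms: acetic anhydride, CC(=O)OC(C)=O
Why: Thiele–Winter acetoxylation, in which acid-catalysed 1,4-addition of acetate to the quinone, aromatisation and peracetylation install the third ring oxygen in one reliable operation.

Step 2
Reactants: 2 benzene-1,2,4-triyl triacetate
Product: 3 1,2,4-trimethoxybenzene
Conditions: Me2SO4, aq NaOH, MeOH, N2, 0 °C → reflux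
Reagents that add atoms: dimethyl sulfate, COS(=O)(=O)OC
Why: One-pot saponification and Williamson O-methylation, in which the air-sensitive triol is trapped as it forms, so that the robust methyl ethers carry the three oxygens through the acidic, basic and oxidative steps that follow.

Step 3
Reactants: 3 1,2,4-trimethoxybenzene; 4 2-ethylacrylic acid
Product: 6 2-ethyl-4,6,7-trimethoxy-2,3-dihydro-1H-inden-1-one (racemic), via arylmethylbutanoic acid 5 (not isolated)
Conditions: PPA (76% P2O5), 100 °C
Reagents that add atoms: none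
Why: Tandem Friedel–Crafts conjugate alkylation and intramolecular acylation in low-P2O5 PPA, in which C5 of 3 (the normal site of electrophilic attack) adds to the CH2 terminus of the protonated acid and acid 5 can then close only onto the adjacent free carbon, which places the carbonyl next to the vicinal OMe pair and fixes the substitution pattern; C2 forms racemic and is flattened in step 5.

Step 4
Reactants: 6 2-ethyl-4,6,7-trimethoxy-2,3-dihydro-1H-inden-1-one; 7 (trimethylsilyl)diazomethane
Product: 9 3-ethyl-5,7,8-trimethoxy-3,4-dihydronaphthalen-2(1H)-one (racemic), via α-silyl ketone 8 (not isolated)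
Conditions: BF3·OEt2, CH2Cl2, −78 → −20 °C; then 1 M HCl, THF, rt
Reagents that add atoms: none
Why: Lewis-acid-promoted diazoalkane–ketone homologation (Tiffeneau–Demjanov-type ring expansion), in which 7 adds to the activated carbonyl and loss of N2 drives a 1,2-shift of the electron-rich aryl carbon that enlarges the five-membered ring to six, the bulky α-silyl ketone 8 resists a second homologation, and any product of the competing alkyl shift (the 1-tetralone isomer) has the same order of ring atoms and is oxidised to the same quinone in step 5.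

Step 5
Reactants: 9 3-ethyl-5,7,8-trimethoxy-3,4-dihydronaphthalen-2(1H)-one
Product: 11 3-ethyl-2-hydroxy-5,7,8-trimethoxynaphthalene-1,4-dione, via 1,2-naphthoquinone 10 (not isolated)
Conditions: O2 (1 atm), KOtBu, t-BuOH, rt; then 1 M HCl
Reagents that add atoms: dioxygen, O=O
Why: Base-promoted autoxidation of a tetralone to a 2-hydroxy-1,4-naphthoquinone, in which the benzylic enolate takes up O2, the 1,2-dione aromatises and is oxidised to 10, and peroxide anion formed in situ adds at C4 so that further oxidation gives 11 as its stable potassium salt, while the aryl methyl ethers stay inert.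

Step 6
Reactants: 11 3-ethyl-2-hydroxy-5,7,8-trimethoxynaphthalene-1,4-dione (two molecules)
Product: 13 (3S)-3-ethyl-3-[(3-ethyl-5,7,8-trimethoxy-1,4-dioxo-1,4-dihydronaphthalen-2-yl)oxy]-5,7,8-trimethoxynaphthalene-1,2,4(3H)-trione, via bis(quinonyloxy)-λ3-iodane 12 (not isolated)
Conditions: Ar*I(OAc)2 (0.52 equiv, enantiomer giving the (3S) product), PhMe, 0 °C, AcOH stripped in vacuo; then CH2Cl2, 4 Å MS, −30 → 0 °C, dark
Reagents that add atoms: none
Why: Proposed new method: enantioselective dehydrodimerisation of a 2-hydroxy-3-alkylnaphthoquinone on a chiral aryl-λ3-iodane; 11 is a vinylogous carboxylic acid and should replace both acetates at trivalent iodine as carboxylic acids do (removal of AcOH also removes the competing acetate nucleophile), one I–O-bound quinonate in 12 is then an umpoled, enolonium-type electrophile at C3 and the oxygen of the second quinonate on the same iodine is delivered to C3 as the iodoarene leaves in the monovalent state (ligand coupling), and the lactamide arms, folded over iodine by N–H···O hydrogen bonds, shield one face of C2=C3 so that the new C3–O bond gives the (S) quaternary centre, which has no α-H and cannot epimerise; the closest known reaction types are chiral-iodane Kita-type dearomatising spirolactonisation of naphthols, iodane-mediated α-acyloxylation of enolisable ketones and the racemic PbO2 dehydrodimerisation of 2-hydroxy-3-alkylnaphthoquinones.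

Step 7
Reactants: 13 (S)-hexamethyl ether
Product: 14 (3S)-3-ethyl-3-[(3-ethyl-5,7,8-trihydroxy-1,4-dioxo-1,4-dihydronaphthalen-2-yl)oxy]-5,7,8-trihydroxynaphthalene-1,2,4(3H)-trione
Conditions: BBr3 (12 equiv), CH2Cl2, −78 → 0 °C; then H2O
Reagents that add atoms: none
Why: Lewis-acid aryl methyl ether cleavage, in which the four peri OMe groups fall quickly through six-membered boron chelates with the neighbouring C=O and the two C7 OMe groups through the catechol-type borate with O8, whereas the bridging ether carbon carries two acyl groups (no ionisation, too hindered for SN2) and the quaternary stereocentre is untouched under these non-basic, non-reducing conditions.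

**Compound list**
1 | 1,4-benzoquinone | O=C1C=CC(=O)C=C1 | starting material
2 | benzene-1,2,4-triyl triacetate | CC(=O)Oc1ccc(OC(C)=O)c(OC(C)=O)c1 | intermediate
3 | 1,2,4-trimethoxybenzene | COc1ccc(OC)c(OC)c1 | intermediate
4 | 2-ethylacrylic acid (2-methylidenebutanoic acid) | CCC(=C)C(=O)O | starting material
5 | 2-[(2,4,5-trimethoxyphenyl)methyl]butanoic acid (racemic, not isolated) | CCC(Cc1cc(OC)c(OC)cc1OC)C(=O)O | intermediate
6 | 2-ethyl-4,6,7-trimethoxy-2,3-dihydro-1H-inden-1-one (racemic) | CCC1Cc2c(OC)cc(OC)c(OC)c2C1=O | intermediate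
7 | (trimethylsilyl)diazomethane | C[Si](C)(C)C=[N+]=[N-] | starting material
8 | 3-ethyl-5,7,8-trimethoxy-1-(trimethylsilyl)-3,4-dihydronaphthalen-2(1H)-one (racemic diastereomer mixture, not isolated) | CCC1Cc2c(OC)cc(OC)c(OC)c2C([Si](C)(C)C)C1=O | intermediate
9 | 3-ethyl-5,7,8-trimethoxy-3,4-dihydronaphthalen-2(1H)-one (racemic) | CCC1Cc2c(OC)cc(OC)c(OC)c2CC1=O | intermediate
10 | 3-ethyl-5,7,8-trimethoxynaphthalene-1,2-dione (not isolated) | CCC1=Cc2c(OC)cc(OC)c(OC)c2C(=O)C1=O | intermediate
11 | 3-ethyl-2-hydroxy-5,7,8-trimethoxynaphthalene-1,4-dione | CCC1=C(O)C(=O)c2c(OC)c(OC)cc(OC)c2C1=O | intermediate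
12 | {2,6-bis[1-(mesitylcarbamoyl)ethoxy]phenyl}bis[(3-ethyl-5,7,8-trimethoxy-1,4-dioxo-1,4-dihydronaphthalen-2-yl)oxy]-λ3-iodane (one enantiomer, not isolated; configuration of the lactamide arms not encoded in the SMILES here or for Ar*I(OAc)2) | CC(Oc1cccc(OC(C)C(=O)Nc2c(C)cc(C)cc2C)c1I(OC3=C(CC)C(=O)c4c(OC)cc(OC)c(OC)c4C3=O)OC5=C(CC)C(=O)c6c(OC)cc(OC)c(OC)c6C5=O)C(=O)Nc7c(C)cc(C)cc7C | intermediate
13 | (3S)-3-ethyl-3-[(3-ethyl-5,7,8-trimethoxy-1,4-dioxo-1,4-dihydronaphthalen-2-yl)oxy]-5,7,8-trimethoxynaphthalene-1,2,4(3H)-trione | CCC1=C(O[C@]2(CC)C(=O)C(=O)c3c(OC)c(OC)cc(OC)c3C2=O)C(=O)c2c(OC)c(OC)cc(OC)c2C1=O | intermediate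
14 | (3S)-3-ethyl-3-[(3-ethyl-5,7,8-trihydroxy-1,4-dioxo-1,4-dihydronaphthalen-2-yl)oxy]-5,7,8-trihydroxynaphthalene-1,2,4(3H)-trione | CCC1=C(O[C@]2(CC)C(=O)C(=O)c3c(O)c(O)cc(O)c3C2=O)C(=O)c2c(O)c(O)cc(O)c2C1=O | target

**Total step count:** 7.
**Longest linear sequence:** 7. The route is linear, and step 6 joins two molecules of the same intermediate.

**Three steps most likely to fail**

Step 6 (the proposed new step).
- Risks: acetate instead of quinonate may be transferred to C3. The activated species may lose a proton from the ethyl CH2 to give a quinone methide. Facial selectivity may be low.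
- Fallback, from 11 back to 13: the known one-electron dehydrodimerisation of 2-hydroxy-3-alkylnaphthoquinones with tetravalent lead (PbO2, AcOH–CH2Cl2, rt) gives the racemic hexamethyl ether F2. Preparative HPLC on a chiral stationary phase then separates (S)-13 from the (R)-hexamethyl ether F3.

Step 7.
- Risks: six ether cleavages have to be completed next to a vinylogous-ester linkage and an electrophilic 1,2-dione. Bromide may add to the quinone carbon and expel the tertiary alkoxide. Any reducing or basic conditions split the dimer back into monomer.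
- Fallback, from 11 back to 14: the order of events is reversed. The robust monomer is demethylated first (48% HBr, AcOH, reflux) to 3-ethyl-2,5,7,8-tetrahydroxynaphthalene-1,4-dione F4. This is dehydrodimerised with PbO2 in AcOH to the racemic target F5. Chiral-phase HPLC then gives 14 and the (R)-enantiomer of the target F6.

Step 4.
- Risks: addition to the hindered, ortho-methoxy aryl ketone may be sluggish. Oxirane formation or a second homologation may compete.
- Fallback, from 6 back to 9: Wittig methylenation (Ph3PCH3Br, KOtBu, THF) gives 2-ethyl-4,6,7-trimethoxy-1-methylidene-2,3-dihydro-1H-indene F1. Its exocyclic alkene undergoes the known oxidative 1,2-aryl-shift ring expansion with PhI(OH)OTs in 95% MeOH to give 9 directly.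

**Further compounds**
F1 | step 4 | 2-ethyl-4,6,7-trimethoxy-1-methylidene-2,3-dihydro-1H-indene (racemic) | CCC1Cc2c(OC)cc(OC)c(OC)c2C1=C
F2 | step 6 | racemic 3-ethyl-3-[(3-ethyl-5,7,8-trimethoxy-1,4-dioxo-1,4-dihydronaphthalen-2-yl)oxy]-5,7,8-trimethoxynaphthalene-1,2,4(3H)-trione | CCC1=C(OC2(CC)C(=O)C(=O)c3c(OC)c(OC)cc(OC)c3C2=O)C(=O)c2c(OC)c(OC)cc(OC)c2C1=O
F3 | step 6 | (3R)-enantiomer of 13 | CCC1=C(O[C@@]2(CC)C(=O)C(=O)c3c(OC)c(OC)cc(OC)c3C2=O)C(=O)c2c(OC)c(OC)cc(OC)c2C1=O
F4 | step 7 | 3-ethyl-2,5,7,8-tetrahydroxynaphthalene-1,4-dione | CCC1=C(O)C(=O)c2c(O)c(O)cc(O)c2C1=O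
F5 | step 7 | racemic 3-ethyl-3-[(3-ethyl-5,7,8-trihydroxy-1,4-dioxo-1,4-dihydronaphthalen-2-yl)oxy]-5,7,8-trihydroxynaphthalene-1,2,4(3H)-trione | CCC1=C(OC2(CC)C(=O)C(=O)c3c(O)c(O)cc(O)c3C2=O)C(=O)c2c(O)c(O)cc(O)c2C1=O
F6 | step 7 | (3R)-enantiomer of 14 | CCC1=C(O[C@@]2(CC)C(=O)C(=O)c3c(O)c(O)cc(O)c3C2=O)C(=O)c2c(O)c(O)cc(O)c2C1=O
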